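Drimane numbering is used for all sections: ring A = C1–C5 and C10, ring B = C5–C10, C11 on C9, C12 on C8. Precursors carry the numbers their atoms will have in the target.

## The problem

Isofeterin (23) is a trans-fused 4,4,10-trimethyldecalin with a 7-coumarinyl ether at C11, and C5, C9 and C10 are antipodal to the drimanes obtainable from sclareolide, so the usual chiral-pool entry gives the wrong enantiomer. There are five stereocentres: quaternary C10 (S), H5 trans to the C10 methyl (5S), an equatorial acetate at C6 cis to H5 (6R), an equatorial CH2OAr at C9 cis to the C10 methyl (9R) and an axial hydroxyl at C3 trans to the C10 methyl (3S). C3 lies across ring A from C10 and cannot be trusted to steer ring B, whereas the C10 methyl, once in place, shields one face of ring B and can relay C5, C6 and C9; the real stereochemical problem is therefore the absolute configuration of the quaternary carbon. The C6 oxygen sits on a carbon that a polyene cyclisation leaves as an unactivated methylene, and it has to be told apart (acetate) from the free C3 hydroxyl. The 8(12)-alkene moves into the ring under acid, is β,γ to any C11 carbonyl and is more reactive towards borane than a ring alkene. The coumarin is an aryl ester and a conjugate acceptor, so strong base, hydride and alkoxide are excluded once it is attached, and its ether oxygen sits on a β-branched primary carbon. The feature that makes the key step possible is that C11 hangs on C9, and C9 is tied to the oxygen-bearing C6 through C7–C8(=C12): the atoms O–C6–C7–C8–C9–C11 are the ring of a δ-lactone, and with an alkene at C5=C10 the array C10=C5–C6–O–C11=C9 of its enol ether is a Claisen array whose [3,3] shift makes the C9–C10 bond and closes ring B.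

## Retrosynthesis

**C11–O(aryl) and O3–Si (23 ⇒ 22 ⇒ 20 + 21).** The aryl ether is cut last, so that the base- and hydride-sensitive coumarin 21 never meets an enolate or LiAlH4. The silyl ether 22 leaves one deprotection after the coupling. The forward reaction must alkylate a phenol with a hindered primary alcohol without touching the C6 acetate.

**C6–O and C5–H (20 ⇒ 19).** Both bonds are removed together to leave the Δ5 alkene of 19. The alternative of carrying a C6 ketone was rejected, because hydride attacks a 6-ketone between two axial methyls from the open face and gives the axial alcohol. Addition of O and H across Δ5 from the face opposite the C10 methyl gives the trans fusion and the equatorial oxygen at once. The forward reaction must choose the trisubstituted alkene over the exocyclic one and put the oxygen on C6.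

**C9–H and the C11 oxidation level (19 ⇒ 18 ⇒ 16).** C11 is taken back to an ester, which makes C9 enolisable. Ester 18 is the C9 epimer of 16, reached through the planar dienolate 17, so the C9 configuration delivered by the key step need not be the final one.

**C9–C10, the key cut (16 ⇒ 12).** Cutting C9–C10 and reconnecting C11 to the C6 oxygen turns the bicyclic ester 16 into the monocyclic lactone 12. Its silyl ketene acetal 13 carries the Claisen array, and the shift passes through silyl ester 14 and acid 15. This cut is preferred over C4–C5/C9–C10 (polyene) or C6–C7 (ene) because it converts the one stereocentre of 12 that is easy to set, the C6 carbinol, into the quaternary C10 with no choice of transition-state shape, and it delivers the Δ5 alkene and the 8(12)-alkene in the same event. The precursor has one ring and two stereocentres fewer. The forward reaction must form a bond to a fully substituted alkene carbon.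

**C11–O6 and C6–C7 (12 ⇒ 9 ⇒ 6 + 8).** Lactone 12 is the cyclised, deconjugated form (via 10 and 11) of the δ-hydroxy enoate 9, which is the γ-adduct of a senecioate dienolate 8 with enal 6. The five carbons C7, C8, C9, C11 and C12 thus arrive as one commercial C5 unit, and the only new stereocentre, C6, is set by a catalytic asymmetric vinylogous aldol reaction.

**Ring A (6 ⇒ 4 ⇒ 3 ⇒ 2 ⇒ 1; 8 ⇒ 7).** Enal 6 is the formylation product of the vinyllithium 5 released from hydrazone 4 of ketone 3, which comes from the hydroxy ketone 1 by silylation (2) and methylation. Compound 1 already holds C3 with the (S) configuration of the target, so C3 is never touched. Dienolate 8 is the silyl enol ether of ester 7.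

## Roads not taken

**Alternative 1:** the most obvious plan is the biomimetic bicyclisation that cuts C4–C5 and C9–C10 together. The precursor would be the epoxy-farnesyl coumarinyl ether A1 with a silyloxy group at the future C6. Cp2TiCl (trivalent titanium) would open the epoxide to the C4 radical, two six-membered closures would follow, and the C8 radical would end as the exocyclic alkene in A2. The chair-chair closure places the C3 hydroxyl equatorial, cis to the C10 methyl, so A2 is the C3 epimer and needs an oxidation and hindered-hydride reduction with the coumarin already present. A1 needs two separately installed stereocentres on a flexible chain, whose match in the cyclisation is not assured. Its C6 oxygen lies allylic between the two reacting alkenes, and O3 and O6 must still be differentiated. The chosen plan takes C3 ready-made and creates the two oxygens at different stages.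

**Alternative 2:** a Robinson-annulation entry from the bicyclic enedione A3 cuts ring A at the enone and keeps C10 from the start. Deconjugative gem-dimethylation would give the Δ5 ketone A4, and hydroboration would then set C5 and C6. A3 maps C3, C5, C9 and C10, but C9 is a ketone and C11 and C12 are missing. Building C9(H)(CH2O) and C8(=CH2) from it needs a homologation, an α-functionalisation and an olefination, each with its own stereochemical question at C9, in a long linear sequence. The chosen plan brings C7–C9, C11 and C12 in one piece.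

**Alternative 3:** an anionic oxy-Cope shift followed by a carbonyl-ene closure, from the same aldol adduct 9. Reduction and silylation would give dienol A5. Its potassium alkoxide would shift C6–C7 to C9–C10 and give aldehyde A6, and an intramolecular carbonyl-ene reaction would re-form C6–C7 with the exocyclic alkene. Here the [3,3] array is acyclic, so chair and boat compete and C9 is not secure. C5 arises by protonation of an exocyclic enolate with no bias. A concerted ene closure can pass hydrogen from C12 only to an oxygen that is axial at C6, between the C4 and C10 methyls, while the target has it equatorial. The lactone version enforces one transition state and leaves C5 and C6 to an addition on the rigid bicycle.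

Key step: step 8

Assumption 1: (S)-3-hydroxy-2,2-dimethylcyclohexan-1-one (1) is taken as a purchasable building block; otherwise it is one step from 2,2-dimethylcyclohexane-1,3-dione by yeast reduction.

Assumption 2: the (R,R)-enantiomer of the bisphosphoramide in step 6 is taken as the one that sends the dienolate to the Re face of aldehyde 6; its antipode serves if the sense is the opposite.

## Route

Step 1
Reactants: 1 (S)-3-hydroxy-2,2-dimethylcyclohexan-1-one
Product: 2 (S)-3-[(tert-butyldimethylsilyl)oxy]-2,2-dimethylcyclohexan-1-one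
Conditions: TBSCl, imidazole, DMF, rt
Reagents that add atoms: tert-butyldimethylsilyl chloride, CC(C)(C)[Si](C)(C)Cl
Why: Standard silylation of a secondary alcohol; the silyl ether masks O3 through all base and hydride steps and is removed only at the end.

Step 2
Reactants: 2 (S)-3-[(tert-butyldimethylsilyl)oxy]-2,2-dimethylcyclohexan-1-one
Product: 3 (3S)-3-[(tert-butyldimethylsilyl)oxy]-2,2,6-trimethylcyclohexan-1-one as a mixture of C6 epimers
Conditions: LiN(iPr)2, THF, −78 °C; MeI, −78 → 0 °C
Reagents that add atoms: iodomethane, CI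
Why: The ketone can enolise only away from the quaternary carbon, so kinetic enolate methylation installs the future C10 methyl; the new centre becomes sp2 in step 4 and its configuration is immaterial.

Step 3
Reactants: 3 (3S)-3-[(tert-butyldimethylsilyl)oxy]-2,2,6-trimethylcyclohexan-1-one
Product: 4 N'-[(3S)-3-[(tert-butyldimethylsilyl)oxy]-2,2,6-trimethylcyclohexylidene]-2,4,6-triisopropylbenzenesulfonohydrazide
Conditions: 2,4,6-(iPr)3C6H2SO2NHNH2, HCl (cat.), MeCN, rt
Reagents that add atoms: 2,4,6-triisopropylbenzenesulfonohydrazide, NNS(=O)(=O)c1c(C(C)C)cc(C(C)C)cc1C(C)C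
Why: Acid-catalysed condensation to the arenesulfonylhydrazone needed for a Shapiro reaction; the triisopropylphenyl group prevents ortho-lithiation in the next step.

Step 4
Reactants: 4 N'-[(3S)-3-[(tert-butyldimethylsilyl)oxy]-2,2,6-trimethylcyclohexylidene]-2,4,6-triisopropylbenzenesulfonohydrazide
Product: 6 (S)-5-[(tert-butyldimethylsilyl)oxy]-2,6,6-trimethylcyclohex-1-ene-1-carbaldehyde, via vinyllithium 5 (not isolated)
Conditions: n-BuLi (2.2 equiv), THF/TMEDA, −78 → 0 °C; DMF, −78 °C → rt; aq. NH4Cl
Reagents that add atoms: N,N-dimethylformamide, CN(C)C=O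
Why: Shapiro reaction: deprotonation at N–H and at the only α-C–H, then loss of sulfinate and N2, gives the tetrasubstituted vinyllithium 5, which DMF formylates; C6 and the C5=C10 alkene are now in place.

Step 5
Reactants: 7 methyl 3-methylbut-2-enoate
Product: 8 tert-butyl[(1-methoxy-3-methylbuta-1,3-dien-1-yl)oxy]dimethylsilane
Conditions: LiN(iPr)2, THF, −78 °C; TBSCl, DMPU, −78 °C → rt
Reagents that add atoms: tert-butyldimethylsilyl chloride, CC(C)(C)[Si](C)(C)Cl
Why: γ-Deprotonation of the enoate at the methyl syn to the carbonyl and O-silylation of the extended enolate give the silyl dienol ether used as the five-carbon nucleophile.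

Step 6
Reactants: 6 (S)-5-[(tert-butyldimethylsilyl)oxy]-2,6,6-trimethylcyclohex-1-ene-1-carbaldehyde; 8 tert-butyl[(1-methoxy-3-methylbuta-1,3-dien-1-yl)oxy]dimethylsilane
Product: 9 methyl (2E,5R)-5-hydroxy-3-methyl-5-[(5S)-5-[(tert-butyldimethylsilyl)oxy]-2,6,6-trimethylcyclohex-1-en-1-yl]pent-2-enoate
Conditions: SiCl4 (1.5 equiv), (R,R)-bisphosphoramide (two N,N'-dimethyl-1,1'-binaphthyl-2,2'-diamine phosphoramide units joined by a pentamethylene chain, 5 mol%), iPr2NEt (10 mol%), CH2Cl2, −78 °C; aq. NaHCO3
Reagents that add atoms: none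
Why: Vinylogous Mukaiyama aldol reaction under Lewis-base activation of SiCl4: the phosphoramide-bound silyl cation activates the aldehyde, the dienolate attacks through its γ-carbon (C7) and the (E)-enoate results; catalyst control of the aldehyde face should set (R)-C6, the only source of absolute configuration for C10.

Step 7
Reactants: 9 methyl (2E,5R)-5-hydroxy-3-methyl-5-[(5S)-5-[(tert-butyldimethylsilyl)oxy]-2,6,6-trimethylcyclohex-1-en-1-yl]pent-2-enoate
Product: 12 (6R)-4-methylidene-6-[(5S)-5-[(tert-butyldimethylsilyl)oxy]-2,6,6-trimethylcyclohex-1-en-1-yl]oxan-2-one, via dilithium dienolate 10 (not isolated), via deconjugated hydroxy ester 11 (not isolated)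
Conditions: LiN(iPr)2 (3.2 equiv), THF/DMPU, −78 °C; AcOH, −78 °C; crude with (ClBu2Sn)2O (5 mol%), PhMe, 90 °C
Reagents that add atoms: none
Why: Deconjugative protonation: with the hydroxyl as its alkoxide, the amide removes a proton from the C12 methyl syn to the ester of the (E)-enoate, and dienolate 10 is protonated kinetically at C9 to give the 8(12)-methylene ester 11; neutral tin-catalysed transesterification then closes the δ-lactone without moving the alkene or ionising the allylic C6–O bond.

Step 8
Reactants: 12 (6R)-4-methylidene-6-[(5S)-5-[(tert-butyldimethylsilyl)oxy]-2,6,6-trimethylcyclohex-1-en-1-yl]oxan-2-one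
Product: 16 methyl (3S,9S,10S)-3-[(tert-butyldimethylsilyl)oxy]drima-5,8(12)-dien-11-oate, via silyl ketene acetal 13 (not isolated), via trimethylsilyl ester 14 (not isolated), via carboxylic acid 15 (not isolated)
Conditions: LiN(SiMe3)2, Me3SiCl, Et3N, THF, −78 °C; PhMe, 105 °C; MeOH then Me3SiCHN2, rt
Reagents that add atoms: (trimethylsilyl)diazomethane, C[Si](C)(C)C=[N+]=[N-]
Why: The amide removes the doubly activated C9 proton (α to the lactone carbonyl and allylic to C8=C12) and Me3SiCl traps the enolate on oxygen as ketene acetal 13. On heating, 13 undergoes the [3,3]-sigmatropic Ireland–Claisen shift through the array C9=C11(OSi)–O–C6–C5=C10: the C9–C10 bond forms as the C6–O bond breaks, the alkene moves to C5=C6 and C11 becomes the silyl carboxylate 14, which methanol cleaves to acid 15 and Me3SiCHN2 methylates. The closest known reaction type is the Claisen ring contraction of ω-alkenyl lactone silyl ketene acetals to cycloalkenecarboxylic acids. Ring B is closed in a ring-contraction mode in which the six-membered lactone is exchanged for the six-membered carbocycle C5–C10, and because C7–C8 ties C6 to C9 the pericyclic array can only be a boat. The quaternary C10 is controlled by C6: the shift is suprafacial and only the C5–C6 rotamer with C7 syn to C10 lets C9 reach C10, so the (R)-carbinol should deliver C9 to the alkene face that makes C10 (S), and C6 is consumed in the process. C9 is set by the boat, which places the ester trans to the C10 methyl; this is the wrong epimer and is corrected in step 9. The step needs enolisation at C9 only and a Claisen shift faster than the Cope shift of the C12=C8–C7–C6–C5=C10 diene; the β,γ-position of the alkene secures the first and the ketene acetal oxygen the second.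

Step 9
Reactants: 16 methyl (3S,9S,10S)-3-[(tert-butyldimethylsilyl)oxy]drima-5,8(12)-dien-11-oate
Product: 18 methyl (3S,9R,10S)-3-[(tert-butyldimethylsilyl)oxy]drima-5,8(12)-dien-11-oate, via lithium dienolate 17 (not isolated)
Conditions: LiN(iPr)2 (1.3 equiv), THF/DMPU, −78 °C; AcOH, −78 °C
Reagents that add atoms: none
Why: Deprotonation at C9 (α to the ester and allylic) gives the extended enolate 17 with C9 planar; kinetic protonation should occur at the α-carbon and from the face opposite the pseudo-axial C10 methyl, which inverts C9, puts the ester cis to that methyl and keeps the exocyclic alkene.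

Step 10
Reactants: 18 methyl (3S,9R,10S)-3-[(tert-butyldimethylsilyl)oxy]drima-5,8(12)-dien-11-oate
Product: 19 (3S,9R,10S)-3-[(tert-butyldimethylsilyl)oxy]drima-5,8(12)-dien-11-ol
Conditions: LiAlH4, Et2O, 0 °C
Reagents that add atoms: none
Why: Hydride reduction of the ester to the C11 primary alcohol; the silyl ether and the unactivated alkenes are inert and no stereocentre is touched.

Step 11
Reactants: 19 (3S,9R,10S)-3-[(tert-butyldimethylsilyl)oxy]drima-5,8(12)-dien-11-ol
Product: 20 (3S,5S,6R,9R,10S)-3-[(tert-butyldimethylsilyl)oxy]-11-hydroxydrim-8(12)-en-6-yl acetate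
Conditions: 9-mesityl-10-methylacridinium tetrafluoroborate (5 mol%), PhSSPh (10 mol%), AcOH (10 equiv), 2,6-lutidine (25 mol%), 1,2-dichloroethane, 450 nm LEDs, rt
Reagents that add atoms: acetic acid, CC(=O)O
Why: Photoredox hydroacetoxylation of a trisubstituted alkene: the excited acridinium should oxidise the electron-richer Δ5 alkene in preference to the 1,1-disubstituted exocyclic one, acetic acid adds to the less substituted C6 from the face opposite the C4 and C10 methyls to leave the tertiary C5 radical, and hydrogen-atom transfer from PhSH on the same open face gives the trans ring fusion. H5 and the C6 acetate thus arrive cis to each other and trans to the C10 methyl (5S, 6R); the equatorial C11 hydroxyl lies across ring B from C6 and cannot intercept the radical cation.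

Step 12
Reactants: 20 (3S,5S,6R,9R,10S)-3-[(tert-butyldimethylsilyl)oxy]-11-hydroxydrim-8(12)-en-6-yl acetate; 21 7-hydroxy-2H-chromen-2-one (umbelliferone)
Product: 22 (3S,5S,6R,9R,10S)-3-[(tert-butyldimethylsilyl)oxy]-11-[(2-oxo-2H-chromen-7-yl)oxy]drim-8(12)-en-6-yl acetate
Conditions: PPh3, DIAD, PhMe, 0 °C → rt
Reagents that add atoms: none
Why: Mitsunobu etherification: the primary C11 alcohol is activated as its alkoxyphosphonium ion and displaced by the acidic phenol in an SN2 step at a CH2 group; acetate, silyl ether and alkene take no part and the coumarin meets neither base nor hydride.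

Step 13
Reactants: 22 (3S,5S,6R,9R,10S)-3-[(tert-butyldimethylsilyl)oxy]-11-[(2-oxo-2H-chromen-7-yl)oxy]drim-8(12)-en-6-yl acetate
Product: 23 isofeterin, (3S,5S,6R,9R,10S)-3-hydroxy-11-[(2-oxo-2H-chromen-7-yl)oxy]drim-8(12)-en-6-yl acetate
Conditions: HF·pyridine, THF/pyridine, 0 °C → rt
Reagents that add atoms: none
Why: Fluoride cleavage of the hindered secondary silyl ether under buffered conditions that leave the acetate, the aryl ether, the coumarin lactone and the exocyclic alkene untouched; C3 keeps the (S) configuration brought in with 1.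

## Compound list

1 | (S)-3-hydroxy-2,2-dimethylcyclohexan-1-one | O=C1CCC[C@H](O)C1(C)C | starting material
2 | (S)-3-[(tert-butyldimethylsilyl)oxy]-2,2-dimethylcyclohexan-1-one | O=C1CCC[C@H](O[Si](C)(C)C(C)(C)C)C1(C)C | intermediate
3 | (3S)-3-[(tert-butyldimethylsilyl)oxy]-2,2,6-trimethylcyclohexan-1-one (C6 epimers) | CC1CC[C@H](O[Si](C)(C)C(C)(C)C)C(C)(C)C1=O | intermediate
4 | N'-[(3S)-3-[(tert-butyldimethylsilyl)oxy]-2,2,6-trimethylcyclohexylidene]-2,4,6-triisopropylbenzenesulfonohydrazide | CC1CC[C@H](O[Si](C)(C)C(C)(C)C)C(C)(C)C1=NNS(=O)(=O)c1c(C(C)C)cc(C(C)C)cc1C(C)C | intermediate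
5 | [(5S)-5-[(tert-butyldimethylsilyl)oxy]-2,6,6-trimethylcyclohex-1-en-1-yl]lithium | [Li]C1=C(C)CC[C@H](O[Si](C)(C)C(C)(C)C)C1(C)C | intermediate (not isolated)
6 | (S)-5-[(tert-butyldimethylsilyl)oxy]-2,6,6-trimethylcyclohex-1-ene-1-carbaldehyde | O=CC1=C(C)CC[C@H](O[Si](C)(C)C(C)(C)C)C1(C)C | intermediate
7 | methyl 3-methylbut-2-enoate | COC(=O)C=C(C)C | starting material
8 | tert-butyl[(1-methoxy-3-methylbuta-1,3-dien-1-yl)oxy]dimethylsilane | COC(O[Si](C)(C)C(C)(C)C)=CC(C)=C | intermediate
9 | methyl (2E,5R)-5-hydroxy-3-methyl-5-[(5S)-5-[(tert-butyldimethylsilyl)oxy]-2,6,6-trimethylcyclohex-1-en-1-yl]pent-2-enoate | COC(=O)/C=C(C)/C[C@@H](O)C1=C(C)CC[C@H](O[Si](C)(C)C(C)(C)C)C1(C)C | intermediate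
10 | dilithium alkoxide dienolate of 9 | [Li+].[Li+].COC([O-])=CC(=C)C[C@@H]([O-])C1=C(C)CC[C@H](O[Si](C)(C)C(C)(C)C)C1(C)C | intermediate (not isolated)
11 | methyl (5R)-5-hydroxy-3-methylidene-5-[(5S)-5-[(tert-butyldimethylsilyl)oxy]-2,6,6-trimethylcyclohex-1-en-1-yl]pentanoate | COC(=O)CC(=C)C[C@@H](O)C1=C(C)CC[C@H](O[Si](C)(C)C(C)(C)C)C1(C)C | intermediate (not isolated)
12 | (6R)-4-methylidene-6-[(5S)-5-[(tert-butyldimethylsilyl)oxy]-2,6,6-trimethylcyclohex-1-en-1-yl]oxan-2-one | O=C1CC(=C)C[C@@H](O1)C1=C(C)CC[C@H](O[Si](C)(C)C(C)(C)C)C1(C)C | intermediate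
13 | trimethylsilyl ketene acetal of 12, trimethyl{[(2R)-4-methylidene-2-[(5S)-5-[(tert-butyldimethylsilyl)oxy]-2,6,6-trimethylcyclohex-1-en-1-yl]-3,4-dihydro-2H-pyran-6-yl]oxy}silane | C[Si](C)(C)OC1=CC(=C)C[C@@H](O1)C1=C(C)CC[C@H](O[Si](C)(C)C(C)(C)C)C1(C)C | intermediate (not isolated)
14 | trimethylsilyl (3S,9S,10S)-3-[(tert-butyldimethylsilyl)oxy]drima-5,8(12)-dien-11-oate | C=C1CC=C2C(C)(C)[C@@H](O[Si](C)(C)C(C)(C)C)CC[C@@]2(C)[C@H]1C(=O)O[Si](C)(C)C | intermediate (not isolated)
15 | (3S,9S,10S)-3-[(tert-butyldimethylsilyl)oxy]drima-5,8(12)-dien-11-oic acid | C=C1CC=C2C(C)(C)[C@@H](O[Si](C)(C)C(C)(C)C)CC[C@@]2(C)[C@H]1C(O)=O | intermediate (not isolated)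
16 | methyl (3S,9S,10S)-3-[(tert-butyldimethylsilyl)oxy]drima-5,8(12)-dien-11-oate (ester trans to the C10 methyl) | C=C1CC=C2C(C)(C)[C@@H](O[Si](C)(C)C(C)(C)C)CC[C@@]2(C)[C@H]1C(=O)OC | intermediate
17 | lithium dienolate of 16 | [Li+].C=C1CC=C2C(C)(C)[C@@H](O[Si](C)(C)C(C)(C)C)CC[C@@]2(C)C1=C([O-])OC | intermediate (not isolated)
18 | methyl (3S,9R,10S)-3-[(tert-butyldimethylsilyl)oxy]drima-5,8(12)-dien-11-oate (ester cis to the C10 methyl) | C=C1CC=C2C(C)(C)[C@@H](O[Si](C)(C)C(C)(C)C)CC[C@@]2(C)[C@@H]1C(=O)OC | intermediate
19 | (3S,9R,10S)-3-[(tert-butyldimethylsilyl)oxy]drima-5,8(12)-dien-11-ol | C=C1CC=C2C(C)(C)[C@@H](O[Si](C)(C)C(C)(C)C)CC[C@@]2(C)[C@@H]1CO | intermediate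
20 | (3S,5S,6R,9R,10S)-3-[(tert-butyldimethylsilyl)oxy]-11-hydroxydrim-8(12)-en-6-yl acetate | C=C1C[C@@H](OC(C)=O)[C@@H]2C(C)(C)[C@@H](O[Si](C)(C)C(C)(C)C)CC[C@@]2(C)[C@@H]1CO | intermediate
21 | 7-hydroxy-2H-chromen-2-one (umbelliferone) | Oc1ccc2ccc(=O)oc2c1 | starting material
22 | (3S,5S,6R,9R,10S)-3-[(tert-butyldimethylsilyl)oxy]-11-[(2-oxo-2H-chromen-7-yl)oxy]drim-8(12)-en-6-yl acetate | C=C1C[C@@H](OC(C)=O)[C@@H]2C(C)(C)[C@@H](O[Si](C)(C)C(C)(C)C)CC[C@@]2(C)[C@@H]1COc1ccc2ccc(=O)oc2c1 | intermediate
23 | isofeterin | C=C1C[C@@H](OC(C)=O)[C@@H]2C(C)(C)[C@@H](O)CC[C@@]2(C)[C@@H]1COc1ccc2ccc(=O)oc2c1 | target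

## Step count and least certain steps

Total step count: 13. Longest linear sequence: 12 steps (1 → 23 through steps 1–4 and 6–13; step 5 prepares 8 on a side branch).

**Step 8 (key step).** The sigmatropic shift may stall, because the enforced boat brings the ketene acetal oxygen over the gem-dimethyl carbon C4 and holds C7 syn to the C10 methyl. During prolonged heating the ketene acetal may be lost by desilylation or C-silylation, or the allylic C6–O bond may ionise, which would erode the transfer of configuration. The fallback sets out from 6 and builds ring B by an intermolecular cycloaddition. Wittig methylenation (Ph3P=CH2, THF) gives the diene tert-butyl{[(1S)-3-ethenyl-2,2,4-trimethylcyclohex-3-en-1-yl]oxy}dimethylsilane F1. A Diels–Alder reaction of F1 with methyl buta-2,3-dienoate (EtAlCl2, CH2Cl2, −78 → 0 °C, or PhMe, 110 °C) across the conjugated allene bond gives 16 together with 18, both of which enter step 9. The route is rejoined at 16. In this fallback the face of C10 is controlled only by the distant C3 silyl ether, so the C10 epimer would have to be removed by chromatography.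

**Step 11.** Single-electron oxidation may be slow for so hindered an alkene, and the radical cation may lose an allylic proton at C7 instead of taking up acetic acid. Discrimination between the two faces in the acetate attack or in the hydrogen-atom transfer may also be incomplete. The fallback sets out from 16, uses only classical reactions and returns at 22. It also moves the C9 protonation of step 9 to a chair-locked trans-decalin, should its facial selectivity be poor in the Δ5 series.
- DBU (PhMe, 80 °C) moves the exocyclic alkene into conjugation and gives methyl (3S,10R)-3-[(tert-butyldimethylsilyl)oxy]drima-5,8-dien-11-oate F4, in which the tetrasubstituted enoate is inert to borane.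
- BH3·SMe2 (THF, 0 °C → rt) then NaBO3 adds H and OH across Δ5 from the face opposite the C10 methyl and gives methyl (3S,5S,6R,10R)-3-[(tert-butyldimethylsilyl)oxy]-6-hydroxydrim-8-en-11-oate F5.
- LiN(iPr)2 (excess, THF/DMPU, −78 °C) then AcOH deconjugates with protonation at C9 anti to the now axial methyl and gives methyl (3S,5S,6R,9R,10R)-3-[(tert-butyldimethylsilyl)oxy]-6-hydroxydrim-8(12)-en-11-oate F6.
- LiAlH4 gives (3S,5S,6R,9R,10S)-3-[(tert-butyldimethylsilyl)oxy]drim-8(12)-ene-6,11-diol F7.
- Mitsunobu coupling with 21, selective for the primary hydroxyl, gives 7-{[(3S,5S,6R,9R,10S)-3-[(tert-butyldimethylsilyl)oxy]-6-hydroxydrim-8(12)-en-11-yl]oxy}-2H-chromen-2-one F8.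
- Ac2O, DMAP and pyridine give 22.

**Step 6.** Addition to an aldehyde flanked by a quaternary carbon and a methyl-bearing alkene carbon may be slow, and the catalyst may lose control of the aldehyde face. The fallback sets out from 6 and 7 and returns at 9. A γ-selective aldol reaction of the lithium dienolate of 7, with both partners bound to Al(OC6H3Ph2-2,6)3 (LiN(iPr)2, PhMe/THF, −78 °C), gives 9 together with its carbinol epimer methyl (2E,5S)-5-hydroxy-3-methyl-5-[(5S)-5-[(tert-butyldimethylsilyl)oxy]-2,6,6-trimethylcyclohex-1-en-1-yl]pent-2-enoate F2. Oxidation of the mixture with 1,1,1-triacetoxy-1,1-dihydro-1,2-benziodoxol-3(1H)-one gives the ketone methyl (2E)-3-methyl-5-oxo-5-[(5S)-5-[(tert-butyldimethylsilyl)oxy]-2,6,6-trimethylcyclohex-1-en-1-yl]pent-2-enoate F3. Reduction with catecholborane and the (S)-B-methyl oxazaborolidine derived from diphenylprolinol (PhMe, −78 °C) returns 9, the alkenyl group acting as the large substituent.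

**Step 12.** Displacement at the β-branched C11, next to the quaternary C10, may be slow, and elimination towards the 8(12),9(11)-diene may compete through the allylic C9–H. The fallback sets out from 20 and returns at 22. (CF3SO2)2O and 2,6-lutidine (CH2Cl2, −78 °C) give the primary triflate (3S,5S,6R,9R,10S)-3-[(tert-butyldimethylsilyl)oxy]-11-[(trifluoromethanesulfonyl)oxy]drim-8(12)-en-6-yl acetate F9. This is displaced at low temperature by the caesium salt of 21 (Cs2CO3, DMF, 0 °C → rt).

## Further compounds

F1 | step 8 | tert-butyl{[(1S)-3-ethenyl-2,2,4-trimethylcyclohex-3-en-1-yl]oxy}dimethylsilane | C=CC1=C(C)CC[C@H](O[Si](C)(C)C(C)(C)C)C1(C)C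
F2 | step 6 | methyl (2E,5S)-5-hydroxy-3-methyl-5-[(5S)-5-[(tert-butyldimethylsilyl)oxy]-2,6,6-trimethylcyclohex-1-en-1-yl]pent-2-enoate | COC(=O)/C=C(C)/C[C@H](O)C1=C(C)CC[C@H](O[Si](C)(C)C(C)(C)C)C1(C)C
F3 | step 6 | methyl (2E)-3-methyl-5-oxo-5-[(5S)-5-[(tert-butyldimethylsilyl)oxy]-2,6,6-trimethylcyclohex-1-en-1-yl]pent-2-enoate | COC(=O)/C=C(C)/CC(=O)C1=C(C)CC[C@H](O[Si](C)(C)C(C)(C)C)C1(C)C
F4 | step 11 | methyl (3S,10R)-3-[(tert-butyldimethylsilyl)oxy]drima-5,8-dien-11-oate | CC1=C(C(=O)OC)[C@]2(C)CC[C@H](O[Si](C)(C)C(C)(C)C)C(C)(C)C2=CC1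
F5 | step 11 | methyl (3S,5S,6R,10R)-3-[(tert-butyldimethylsilyl)oxy]-6-hydroxydrim-8-en-11-oate | CC1=C(C(=O)OC)[C@]2(C)CC[C@H](O[Si](C)(C)C(C)(C)C)C(C)(C)[C@H]2[C@H](O)C1
F6 | step 11 | methyl (3S,5S,6R,9R,10R)-3-[(tert-butyldimethylsilyl)oxy]-6-hydroxydrim-8(12)-en-11-oate | C=C1C[C@@H](O)[C@@H]2C(C)(C)[C@@H](O[Si](C)(C)C(C)(C)C)CC[C@@]2(C)[C@@H]1C(=O)OC
F7 | step 11 | (3S,5S,6R,9R,10S)-3-[(tert-butyldimethylsilyl)oxy]drim-8(12)-ene-6,11-diol | C=C1C[C@@H](O)[C@@H]2C(C)(C)[C@@H](O[Si](C)(C)C(C)(C)C)CC[C@@]2(C)[C@@H]1CO
F8 | step 11 | 7-{[(3S,5S,6R,9R,10S)-3-[(tert-butyldimethylsilyl)oxy]-6-hydroxydrim-8(12)-en-11-yl]oxy}-2H-chromen-2-one | C=C1C[C@@H](O)[C@@H]2C(C)(C)[C@@H](O[Si](C)(C)C(C)(C)C)CC[C@@]2(C)[C@@H]1COc1ccc2ccc(=O)oc2c1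
F9 | step 12 | (3S,5S,6R,9R,10S)-3-[(tert-butyldimethylsilyl)oxy]-11-[(trifluoromethanesulfonyl)oxy]drim-8(12)-en-6-yl acetate | C=C1C[C@@H](OC(C)=O)[C@@H]2C(C)(C)[C@@H](O[Si](C)(C)C(C)(C)C)CC[C@@]2(C)[C@@H]1COS(=O)(=O)C(F)(F)F
A1 | alternative 1 | 7-{[(2E,5R,6E)-5-[(tert-butyldimethylsilyl)oxy]-9-[(2R)-3,3-dimethyloxiran-2-yl]-3,7-dimethylnona-2,6-dien-1-yl]oxy}-2H-chromen-2-one | CC1(C)O[C@@H]1CC/C(C)=C/[C@H](O[Si](C)(C)C(C)(C)C)C/C(C)=C/COc1ccc2ccc(=O)oc2c1
A2 | alternative 1 | 7-{[(3R,5S,6R,9R,10S)-6-[(tert-butyldimethylsilyl)oxy]-3-hydroxydrim-8(12)-en-11-yl]oxy}-2H-chromen-2-one | C=C1C[C@@H](O[Si](C)(C)C(C)(C)C)[C@@H]2C(C)(C)[C@H](O)CC[C@@]2(C)[C@@H]1COc1ccc2ccc(=O)oc2c1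
A3 | alternative 2 | (R)-8a-methyl-3,4,8,8a-tetrahydronaphthalene-1,6(2H,7H)-dione | C[C@@]12CCC(=O)C=C1CCCC2=O
A4 | alternative 2 | 9,9-ethylenedioxy-4,4,10-trimethyl-Δ5-octalin-3-one (drimane numbering, C10 as in 23) | CC1(C)C(=O)CC[C@]2(C)C1=CCCC21OCCO1
A5 | alternative 3 | (1R,3E)-5-[(tert-butyldimethylsilyl)oxy]-3-methyl-1-[(5S)-5-[(tert-butyldimethylsilyl)oxy]-2,6,6-trimethylcyclohex-1-en-1-yl]pent-3-en-1-ol | CC(C)(C)[Si](C)(C)OC/C=C(C)/C[C@@H](O)C1=C(C)CC[C@H](O[Si](C)(C)C(C)(C)C)C1(C)C
A6 | alternative 3 | 3,11-bis[(tert-butyldimethylsilyl)oxy]-6,7-secodrim-7-en-6-al (C3, C5, C9 and C10 as in 23) | C=C(C)[C@@H](CO[Si](C)(C)C(C)(C)C)[C@]1(C)CC[C@H](O[Si](C)(C)C(C)(C)C)C(C)(C)[C@H]1C=O
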